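Abbreviations and conventions: TBS = tert-butyldimethylsilyl, TMS = trimethylsilyl. Positions are given in carotenoid numbering (ring A: C1–C6, chain C7–C15; ring B and its chain half primed). Two residue names shorten the compound names:
RA = (1R,2R,4S)-4-(TBS-oxy)-2,6,6-trimethyl-1,2-bis(TMS-oxy)cyclohexyl (ring A, attached through C6);
RB = (2S,6S,7aR)-6-(TBS-oxy)-4,4,7a-trimethyl-2,4,5,6,7,7a-hexahydro-1-benzofuran-2-yl (ring B, attached through C8′).

## Analysis of the target

CNP0210286.3 is an unsymmetrical C40 carotenoid: an all-E octaene chain (C7=C8 to C9′=C10′) carries a cyclohexane-3,5,6-triol at one end (ring A) and, at the other, a cyclohexane fused across C5′–C6′ to a 2,5-dihydrofuran whose oxygen bridges C5′ and C8′ (ring B). There are six stereocentres, three per end group: C3 (S), C5 (R) and C6 (R) in ring A, and C3′ (S), C5′ (R) and C8′ (S) in ring B. Nothing relays configuration along the chain, so each end has to be made enantiopure on its own. In ring A the hydroxyls on C3 and C6 share one face and the hydroxyl on C5 lies on the other; in ring B the ether oxygen on C5′ is trans to the C3′ hydroxyl and the polyene at C8′ is cis to the C5′ methyl group. The sensitive sites are the tertiary allylic C6 hydroxyl (ionises in acid), the doubly allylic C8′–O bond (opens and epimerises in acid), the polyene (light, oxygen, acid, E/Z drift) and, among intermediates, any ring A aldehyde with a free O5 or O6 (retro-aldol cleavage of C5–C6, α-ketol shift). The difficulty sits in two fully substituted, oxygen-bearing carbons (C5 and C6) wedged between C1 with its two methyl groups and C4, with no SN2 chemistry possible at C6, and in joining the halves and freeing four hydroxyls without acid. The strategy rests on the trans C5/C6 diol of ring A with O6 cis to O3: a C5–C6 oxirane on the face of the C3 hydroxyl already holds O6 correctly, and cleaving its C5–O bond by backside attack of water places O5 on the opposite face, which is the target triad.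

## Retrosynthetic reasoning

40 back to 39. Only the four silyl ethers are removed in the last step. The free tetrol, with its acid-labile C6 hydroxyl and C8′–O bond, therefore never meets a reagent other than the one that unmasks it.

39 back to 24 and 37. The chain is cut at C15=C15′. The cut gives two C20 halves of equal size, the double bond is disubstituted so a Z isomer relaxes thermally, and a Wittig condensation of ylide 38 (from 37) with aldehyde 24 forms it under base only. Cuts nearer either ring would make one partner small and the other a long, fragile polyenal.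

24 back to 14, 15 and 20. C7=C8 and C11=C12 are cut as olefination bonds. C9=C10 arrives inside the C5 ester phosphonate 15 (through its anion 16) and C13=C14 inside the C5 nitrile phosphonate 20 (through its anion 21). The first cycle is olefination, reduction and allylic oxidation (17, 18, 19). The second needs only olefination to nitrile 22 and one partial reduction through aldimine 23, because the nitrile carbon is already at the aldehyde oxidation level. The forward reactions must give E geometry and tolerate the crowded aldehyde 14.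

14 back to 10. C7 is taken from the ester level of 10 through alcohol 13 to aldehyde 14. Before that, O3 is silylated (11) and then O5 and O6 (12), because 14 with a free O5 would be a β-hydroxy aldehyde and with a free O6 an α-ketol.

10 back to 9 (key disconnection). The C5–O bond is cut and the oxygen is returned to an oxirane spanning C5–C6. The cut is made here because the ester on C6 forbids charge at C6 and so dictates which oxirane bond breaks, and because anti opening converts a single, easily controlled element (the oxirane face) into the trans relation of O5 to both O3 and O6. The forward reaction must be an invertive hydrolysis at C5 only.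

9 back to 8, 7, 4, 2 and 1. The oxirane oxygen is removed to give the homoallylic alcohol 8, whose hydroxyl is the handle for face control. 8 comes from its silyl ether 7. The C6–C7 bond of 7 is cut to enol triflate 4, carbon monoxide 5 and methanol 6. 4 comes through enolate 3 from the silyl ether 2 of (4R,6R)-actinol 1, which supplies C3 in the right absolute configuration.

37 back to 30. The chain of ring B is grown in C5 units as well: bromide 36 and alcohol 35 come from ester 34, made from aldehyde 32 and 15 (through its sodium salt 33), and 32 comes through alcohol 31 from the C15 ester 30. The ester phosphonate is kept for this half because it must end at the alcohol level for the phosphonium salt, whereas the ring A half ends at the aldehyde level and takes the nitrile.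

30 back to 29, 27, 26, 25 and 7. The C8′–O bond is cut, returning the oxygen to a C5′–C6′ oxirane in 29. The forward acid-induced rearrangement keeps C5′ but closes at C8′ without facial control, so a separation and a recycling loop belong to this step. 29 comes from aldehyde 27 and 15 (through its potassium salt 28), 27 from epoxy alcohol 26, and 26 from allylic alcohol 25 by a reagent-controlled epoxidation on the face opposite to the one used for ring A. 25 is the reduction product of 7, so one intermediate serves both rings.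

## Alternatives that were turned down

Alternative 1: The C3–O and C6–O bonds of ring A are disconnected together, back to an achiral cyclohexadiene, safranol TBS ether A1. In the forward direction a sensitised photooxygenation adds across C3=C4–C5=C6 in one [4+2] event and gives the bicyclic endoperoxide A2. In its favour, two C–O bonds form in one step, their cis relation is guaranteed by the suprafacial addition, the starting diene is cheap, and C7 is already at the alcohol level. Against it, A1 has no stereocentre, so A2 is racemic and a resolution has to follow. The O–O bond must still be reduced. The third oxygen is still missing: the remaining C4=C5 alkene would have to be hydrated at C5 on the face opposite both bridge oxygens. Ene reactions at the allylic methyl and methylene groups also compete with the cycloaddition. On bonds formed per step this alternative is stronger than steps 5 and 6 of the chosen route, which add O6 and O5 one after the other. The chosen strategy offers instead absolute configuration at no cost from 1, no resolution, all three oxygens with each relation enforced by mechanism (delivery, then inversion), and the shared intermediate 7.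

Alternative 2: The C8′–O bond of ring B is disconnected to a 5′,8′-peroxide, the 3,6-dihydro-1,2-dioxine A3 fused at C5′–C6′. In the forward direction a phosphine takes up one peroxide oxygen and the C5′ alkoxide displaces the activated oxygen at C8′ with inversion, closing the dihydrofuran of the C15 furanoid ester A4. A4 is the same compound as 30. In its favour, C8′ is set stereospecifically from the geometry of the peroxide; on this point it is stronger than step 20, which closes the ring on either face of C8′. Against it, it does nothing for ring A, the harder end. A3 must first be made by photooxygenation across the ring/side-chain diene C5′=C6′–C7′=C8′, so the stereochemical question is moved from C8′ to the face of attack at C5′, which only the remote C3′ substituent can bias. Ene pathways and peroxide handling add further risk. It could be grafted onto the chosen route as a second entry to 30. The chosen strategy offers in its place the solution of the ring A triad, a classical ring B rearrangement with a recycling loop, and a stereospecific backup for C8′.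

Alternative 3: The C10–C11 bond is disconnected with a ring opening. A C10-lithio diene, made by halogen–lithium exchange from the protected ring A dienyl iodide A5, adds to C2 of 4-methylpyrylium tetrafluoroborate A6; the 2H-pyran opens electrocyclically to a dienal and a catalytic isomerisation turns C13=C14 to E, giving the C20 polyenal A7. A7 differs from 24 only in the silyl groups on O5 and O6. In its favour, five chain carbons, the methyl branch and the aldehyde arrive in one step, where the chosen route needs two (steps 14 and 15); on step count for this stretch it is stronger. Against it, it presupposes the protected triol and so leaves the stereotriad unsolved. It needs a geometrically pure dienyl iodide. It exposes three silyl ethers to a strongly basic organolithium, with risk of silyl migration. It also delivers the Z isomer first, so an equilibration of a tetraenal is built in. The chosen olefinations give E directly and are routine. The value of the chosen strategy lies earlier, in the conversion of 9 into 10, and this alternative could at most replace part of the chain building (steps 11 to 15).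

Key step: step 6

Remark on the chemistry: the registry entry is read as the all-E (3S,5R,6R,3′S,5′R,8′S) isomer written in its SMILES. 1, 15 and 20 are taken as commercial; the two phosphonates are sold as E/Z mixtures whose allyl anions equilibrate, and minor Z isomers from the olefinations are removed by chromatography.

## Route

Step 1
Reactants: 1 (4R,6R)-actinol [(4R,6R)-4-hydroxy-2,2,6-trimethylcyclohexan-1-one]
Product: 2 (4R,6R)-4-(TBS-oxy)-2,2,6-trimethylcyclohexan-1-one
Conditions: TBSCl, imidazole, DMF, rt
Reagents that add atoms: tert-butyldimethylsilyl chloride, CC(C)(C)[Si](C)(C)Cl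
Why: Routine silylation of a secondary alcohol; it masks the hydroxyl before enolate chemistry and touches no stereocentre.

Step 2
Reactants: 2 (4R,6R)-4-(TBS-oxy)-2,2,6-trimethylcyclohexan-1-one
Product: 4 (4R)-4-(TBS-oxy)-2,6,6-trimethylcyclohex-1-en-1-yl trifluoromethanesulfonate, via lithium enolate 3 (not isolated)
Conditions: LiN(i-Pr)2, THF, −78 → 0 °C; PhNTf2, −78 °C → rt
Reagents that add atoms: N-phenylbis(trifluoromethanesulfonimide), O=S(=O)(N(c1ccccc1)S(=O)(=O)C(F)(F)F)C(F)(F)F
Why: Only the methyl-bearing α-carbon has a hydrogen (the other is quaternary), so one enolate forms and its O-sulfonylation gives the tetrasubstituted enol triflate; the methyl stereocentre is erased on purpose and C3 is untouched.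

Step 3
Reactants: 4 (4R)-4-(TBS-oxy)-2,6,6-trimethylcyclohex-1-en-1-yl trifluoromethanesulfonate; 5 carbon monoxide; 6 methanol
Product: 7 methyl (4R)-4-(TBS-oxy)-2,6,6-trimethylcyclohex-1-ene-1-carboxylate
Conditions: Pd(OAc)2 (cat.), PPh3, Et3N, CO (1 atm), MeOH/DMF, 60 °C
Reagents that add atoms: none
Why: Palladium-catalysed alkoxycarbonylation of an enol triflate: zerovalent palladium formed in situ inserts into the C–OTf bond, CO inserts and methanol cleaves the acyl complex; this forms the C6–C7 bond and installs the ester that later steers the oxirane opening.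

Step 4
Reactants: 7 methyl (4R)-4-(TBS-oxy)-2,6,6-trimethylcyclohex-1-ene-1-carboxylate
Product: 8 methyl (4R)-4-hydroxy-2,6,6-trimethylcyclohex-1-ene-1-carboxylate
Conditions: TsOH·H2O (cat.), MeOH, rt
Reagents that add atoms: none
Why: Acid-catalysed transfer of the silyl group to methanol frees the homoallylic hydroxyl that is needed as directing group; the hindered enoate and the stereocentre are inert here.

Step 5
Reactants: 8 methyl (4R)-4-hydroxy-2,6,6-trimethylcyclohex-1-ene-1-carboxylate
Product: 9 methyl (1R,4S,6S)-4-hydroxy-2,2,6-trimethyl-7-oxabicyclo[4.1.0]heptane-1-carboxylate (oxirane cis to the hydroxyl)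
Conditions: VO(acac)2 (cat.), t-BuOOH, PhMe, rt → 50 °C
Reagents that add atoms: tert-butyl hydroperoxide, CC(C)(C)OO
Why: Hydroxyl-directed vanadium-catalysed epoxidation of a homoallylic cyclohexenol: the C3 alkoxide binds the vanadium alkylperoxo species and delivers oxygen to its own face, which sets C5 and C6 together cis to the C3 hydroxyl; the ester is twisted out of conjugation by its two flanking substituents, so the tetrasubstituted alkene should stay nucleophilic enough.

Step 6
Reactants: 9 methyl (1R,4S,6S)-4-hydroxy-2,2,6-trimethyl-7-oxabicyclo[4.1.0]heptane-1-carboxylate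
Product: 10 methyl (1R,2R,4S)-1,2,4-trihydroxy-2,6,6-trimethylcyclohexane-1-carboxylate
Conditions: HClO4 (7% aq), THF, 0 °C → rt
Reagents that add atoms: water, O
Why: The oxirane oxygen is protonated reversibly and the C5–O bond lengthens, because C5 is tertiary and can carry positive charge whereas C6 bears the electron-withdrawing ester; water then attacks C5 from the face opposite the departing oxygen in a borderline SN2 process, and proton loss gives the diol with the oxirane oxygen still on C6. The closest known reaction type is the acid-catalysed hydrolysis of glycidic esters at the carbon remote from the carbonyl, combined with the trans-diaxial (Fürst–Plattner) opening of 1-methylcyclohexene oxides at their tertiary carbon. No ring is closed: the three-membered ring is opened and the cyclohexane is untouched. The one new stereocentre is C5, fixed by inversion relative to the oxirane, whose face was fixed by the C3 hydroxyl in step 5, so O5 ends trans to both O3 and O6; C6 keeps its oxygen with retention and C3 is a spectator. The step needs regioselectivity for C5 over C6, which is secured by the ester on C6, by the shielding of C6 between C1 and C5, and by the half-chair with an equatorial C3 hydroxyl, from which only attack at C5 leads directly to a chair with diaxial oxygens. It also needs anti over syn addition and substitution over proton loss, which the large excess of water, the low temperature and the non-nucleophilic perchlorate counter-ion should favour. The C3 hydroxyl lies on the oxirane face and is trans to the ester, so it can neither intercept C5 nor lactonise.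

Step 7
Reactants: 10 methyl (1R,2R,4S)-1,2,4-trihydroxy-2,6,6-trimethylcyclohexane-1-carboxylate
Product: 11 methyl (1R,2R,4S)-4-(TBS-oxy)-1,2-dihydroxy-2,6,6-trimethylcyclohexane-1-carboxylate
Conditions: TBSCl, imidazole, DMF, 0 °C → rt
Reagents that add atoms: tert-butyldimethylsilyl chloride, CC(C)(C)[Si](C)(C)Cl
Why: Only the secondary C3 hydroxyl is accessible to the chlorosilane; the two tertiary hydroxyls do not react under these conditions.

Step 8
Reactants: 11 methyl (1R,2R,4S)-4-(TBS-oxy)-1,2-dihydroxy-2,6,6-trimethylcyclohexane-1-carboxylate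
Product: 12 methyl (1R,2R,4S)-4-(TBS-oxy)-2,6,6-trimethyl-1,2-bis(TMS-oxy)cyclohexane-1-carboxylate
Conditions: Me3SiOTf, 2,6-lutidine, CH2Cl2, −78 → 0 °C
Reagents that add atoms: trimethylsilyl trifluoromethanesulfonate, C[Si](C)(C)OS(=O)(=O)C(F)(F)F
Why: The silyl triflate is reactive and small enough to cap both hindered tertiary hydroxyls; with O5 and O6 blocked, the later C7 aldehyde can undergo neither retro-aldol cleavage of C5–C6 nor an α-ketol shift.

Step 9
Reactants: 12 methyl (1R,2R,4S)-4-(TBS-oxy)-2,6,6-trimethyl-1,2-bis(TMS-oxy)cyclohexane-1-carboxylate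
Product: 13 [(1S,2R,4S)-4-(TBS-oxy)-2,6,6-trimethyl-1,2-bis(TMS-oxy)cyclohexyl]methanol
Conditions: i-Bu2AlH, CH2Cl2, −78 → 0 °C; aq potassium sodium tartrate
Reagents that add atoms: none
Why: Hydride reduction of the ester to the primary alcohol (the C6 descriptor changes only through the CIP ranking); a cold quench keeps the neighbouring silyl group from migrating to the new alkoxide.

Step 10
Reactants: 13 [(1S,2R,4S)-4-(TBS-oxy)-2,6,6-trimethyl-1,2-bis(TMS-oxy)cyclohexyl]methanol
Product: 14 (1R,2R,4S)-4-(TBS-oxy)-2,6,6-trimethyl-1,2-bis(TMS-oxy)cyclohexane-1-carbaldehyde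
Conditions: Dess–Martin periodinane, pyridine, CH2Cl2, 0 °C → rt
Reagents that add atoms: none
Why: Buffered hypervalent-iodine oxidation copes with neopentyl alcohols and stops at the aldehyde, which has no α-hydrogen and cannot epimerise.

Step 11
Reactants: 14 (1R,2R,4S)-4-(TBS-oxy)-2,6,6-trimethyl-1,2-bis(TMS-oxy)cyclohexane-1-carbaldehyde; 15 triethyl 3-methyl-4-phosphonocrotonate
Product: 17 ethyl (2E,4E)-3-methyl-5-RA-penta-2,4-dienoate, via lithiated phosphonate 16 (not isolated)
Conditions: LiN(SiMe3)2, THF/DMPU, −78 → 0 °C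
Reagents that add atoms: none
Why: Horner–Wadsworth–Emmons olefination: the stabilised anion should give the new C7=C8 bond E, and the C9=C10 bond of the reagent settles as E in the allyl anion; the lithium counter-ion activates the crowded carbonyl.

Step 12
Reactants: 17 ethyl (2E,4E)-3-methyl-5-RA-penta-2,4-dienoate
Product: 18 (2E,4E)-3-methyl-5-RA-penta-2,4-dien-1-ol
Conditions: i-Bu2AlH, CH2Cl2, −78 °C; aq potassium sodium tartrate
Reagents that add atoms: none
Why: 1,2-Reduction of the dienoate to the allylic alcohol; silyl ethers and double-bond geometry are unaffected.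

Step 13
Reactants: 18 (2E,4E)-3-methyl-5-RA-penta-2,4-dien-1-ol
Product: 19 (2E,4E)-3-methyl-5-RA-penta-2,4-dienal
Conditions: MnO2 (excess), CH2Cl2, rt
Reagents that add atoms: none
Why: Selective oxidation of an allylic alcohol on the oxide surface under neutral conditions.

Step 14
Reactants: 19 (2E,4E)-3-methyl-5-RA-penta-2,4-dienal; 20 diethyl [(2E)-3-cyano-2-methylprop-2-en-1-yl]phosphonate
Product: 22 (2E,4E,6E,8E)-3,7-dimethyl-9-RA-nona-2,4,6,8-tetraenenitrile, via lithiated nitrile phosphonate 21 (not isolated)
Conditions: LiN(SiMe3)2, THF/DMPU, −78 → 0 °C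
Reagents that add atoms: none
Why: Horner–Wadsworth–Emmons extension of an unhindered enal with the C5 nitrile phosphonate, the standard way from a C15 aldehyde to a retinonitrile-type C20 nitrile; it forms C11=C12 as E and brings in C13=C14 with C15 already at the aldehyde oxidation level.

Step 15
Reactants: 22 (2E,4E,6E,8E)-3,7-dimethyl-9-RA-nona-2,4,6,8-tetraenenitrile
Product: 24 (2E,4E,6E,8E)-3,7-dimethyl-9-RA-nona-2,4,6,8-tetraenal, via aluminium aldimine 23 (not isolated)
Conditions: i-Bu2AlH, CH2Cl2, −78 °C; wet SiO2, Et2O, 0 °C, dark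
Reagents that add atoms: water, O
Why: Partial hydride reduction of a nitrile: one hydride adds to give the N-aluminio aldimine, which is not reduced further in the cold and is hydrolysed on wet silica to the polyenal, the standard way from a retinonitrile-type nitrile to its aldehyde; silyl ethers and double-bond geometry are not touched.

Step 16
Reactants: 7 methyl (4R)-4-(TBS-oxy)-2,6,6-trimethylcyclohex-1-ene-1-carboxylate
Product: 25 [(4R)-4-(TBS-oxy)-2,6,6-trimethylcyclohex-1-en-1-yl]methanol
Conditions: i-Bu2AlH, CH2Cl2, −78 → 0 °C; aq potassium sodium tartrate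
Reagents that add atoms: none
Why: Reduction of the enoate to the allylic alcohol, which is the substrate class the next epoxidation needs.

Step 17
Reactants: 25 [(4R)-4-(TBS-oxy)-2,6,6-trimethylcyclohex-1-en-1-yl]methanol
Product: 26 [(1R,4S,6R)-4-(TBS-oxy)-2,2,6-trimethyl-7-oxabicyclo[4.1.0]heptan-1-yl]methanol (oxirane trans to the silyloxy group)
Conditions: Ti(Oi-Pr)4 (cat.), D-(−)-diethyl tartrate (cat.), t-BuOOH, 4 Å MS, CH2Cl2, −20 °C
Reagents that add atoms: tert-butyl hydroperoxide, CC(C)(C)OO
Why: Katsuki–Sharpless epoxidation of an allylic alcohol; the D-(−)-tartrate catalyst delivers oxygen to the face opposite the C3′ silyloxy group (reagent control), setting C5′ as R together with C6′.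

Step 18
Reactants: 26 [(1R,4S,6R)-4-(TBS-oxy)-2,2,6-trimethyl-7-oxabicyclo[4.1.0]heptan-1-yl]methanol
Product: 27 (1S,4S,6R)-4-(TBS-oxy)-2,2,6-trimethyl-7-oxabicyclo[4.1.0]heptane-1-carbaldehyde
Conditions: Dess–Martin periodinane, pyridine, CH2Cl2, 0 °C → rt
Reagents that add atoms: none
Why: Buffered oxidation to the non-enolisable epoxy aldehyde; the pyridine protects the acid-sensitive oxirane.

Step 19
Reactants: 27 (1S,4S,6R)-4-(TBS-oxy)-2,2,6-trimethyl-7-oxabicyclo[4.1.0]heptane-1-carbaldehyde; 15 triethyl 3-methyl-4-phosphonocrotonate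
Product: 29 ethyl (2E,4E)-5-[(1S,4S,6R)-4-(TBS-oxy)-2,2,6-trimethyl-7-oxabicyclo[4.1.0]heptan-1-yl]-3-methylpenta-2,4-dienoate, via potassium phosphonate salt 28 (not isolated)
Conditions: KN(SiMe3)2, THF, −78 → 0 °C
Reagents that add atoms: none
Why: Horner–Wadsworth–Emmons olefination of an epoxy aldehyde whose oxirane ties back the α-substituents, giving the 7′E,9′E dienoate; the aldehyde cannot enolise and the oxirane is stable to the potassium salt.

Step 20
Reactants: 29 ethyl (2E,4E)-5-[(1S,4S,6R)-4-(TBS-oxy)-2,2,6-trimethyl-7-oxabicyclo[4.1.0]heptan-1-yl]-3-methylpenta-2,4-dienoate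
Product: 30 ethyl (2E)-3-RB-but-2-enoate
Conditions: camphor-10-sulfonic acid (cat.), CH2Cl2, 0 °C → rt; chromatographic separation at C8′
Reagents that add atoms: none
Why: Acid-induced 5,6-epoxide to 5,8-furanoid rearrangement: protonation breaks the allylic C6′–O bond, and O5′ (configuration at C5′ retained) closes on C8′ of the allyl cation to leave the C6′=C7′ double bond. C8′ is not controlled by the substrate, so closure on both faces is expected; chromatography keeps the 8′S material, and the other fraction can be returned to the same acid, which re-ionises the C8′–O bond and re-equilibrates it.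

Step 21
Reactants: 30 ethyl (2E)-3-RB-but-2-enoate
Product: 31 (2E)-3-RB-but-2-en-1-ol
Conditions: i-Bu2AlH, CH2Cl2, −78 °C; aq potassium sodium tartrate
Reagents that add atoms: none
Why: Ester to allylic alcohol under non-acidic, non-basic conditions that leave C8′ untouched.

Step 22
Reactants: 31 (2E)-3-RB-but-2-en-1-ol
Product: 32 (2E)-3-RB-but-2-enal
Conditions: MnO2 (excess), CH2Cl2, rt
Reagents that add atoms: none
Why: Neutral allylic oxidation; no acid or base reaches the C8′–H, which is γ to the new carbonyl.

Step 23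
Reactants: 32 (2E)-3-RB-but-2-enal; 15 triethyl 3-methyl-4-phosphonocrotonate
Product: 34 ethyl (2E,4E,6E)-3-methyl-7-RB-octa-2,4,6-trienoate, via sodium phosphonate salt 33 (not isolated)
Conditions: NaN(SiMe3)2 (no excess over 15), THF, −78 → 0 °C
Reagents that add atoms: none
Why: Horner–Wadsworth–Emmons extension forming C11′=C12′ as E; the sodium salt is pre-formed so that no free amide base can remove the γ-proton at C8′.

Step 24
Reactants: 34 ethyl (2E,4E,6E)-3-methyl-7-RB-octa-2,4,6-trienoate
Product: 35 (2E,4E,6E)-3-methyl-7-RB-octa-2,4,6-trien-1-ol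
Conditions: i-Bu2AlH, CH2Cl2, −78 °C; aq potassium sodium tartrate
Reagents that add atoms: none
Why: Hydride reduction of the trienoate to the allylic alcohol, as in step 21.

Step 25
Reactants: 35 (2E,4E,6E)-3-methyl-7-RB-octa-2,4,6-trien-1-ol
Product: 37 [(2E,4E,6E)-3-methyl-7-RB-octa-2,4,6-trien-1-yl]triphenylphosphonium bromide, via allylic bromide 36 (not isolated)
Conditions: CBr4, PPh3, 2,6-lutidine, CH2Cl2, −20 °C; then PPh3, 0 °C → rt
Reagents that add atoms: triphenylphosphine, c1ccccc1P(c1ccccc1)c1ccccc1; carbon tetrabromide, BrC(Br)(Br)Br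
Why: Appel bromination of the primary allylic alcohol under buffered, acid-free conditions, followed at once by SN2 quaternisation of triphenylphosphine; the usual acidic phosphonium-salt protocol is avoided because it would ionise the C8′–O bond.

Step 26
Reactants: 37 [(2E,4E,6E)-3-methyl-7-RB-octa-2,4,6-trien-1-yl]triphenylphosphonium bromide; 24 (2E,4E,6E,8E)-3,7-dimethyl-9-RA-nona-2,4,6,8-tetraenal
Product: 39 (3S,5R,6R,3′S,5′R,8′S)-3,3′-bis(TBS-oxy)-5,6-bis(TMS-oxy)-5′,8′-epoxy-5,6,5′,8′-tetrahydro-β,β-carotene (all-E), via phosphorus ylide 38 (not isolated)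
Conditions: NaN(SiMe3)2, THF, −78 °C; add 24, −78 °C → rt; then heptane, 80 °C, dark
Reagents that add atoms: none
Why: Wittig condensation of a polyenyl ylide with a polyenal forms C15=C15′ under base only; the central double bond is disubstituted, so any 15-cis isomer should relax to all-E on heating.

Step 27
Reactants: 39 (3S,5R,6R,3′S,5′R,8′S)-3,3′-bis(TBS-oxy)-5,6-bis(TMS-oxy)-5′,8′-epoxy-5,6,5′,8′-tetrahydro-β,β-carotene (all-E)
Product: 40 CNP0210286.3 [(3S,5R,6R,3′S,5′R,8′S)-5′,8′-epoxy-5,6,5′,8′-tetrahydro-β,β-carotene-3,5,6,3′-tetrol (all-E)]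
Conditions: Bu4NF, THF, 0 °C → rt, dark, argon
Reagents that add atoms: none
Why: Fluoride cleaves the two secondary TBS and the two tertiary TMS ethers without acid, so neither the allylic C6 hydroxyl nor the C8′–O bond is ionised and no stereocentre is disturbed.

## Compound list

1 | (4R,6R)-actinol, (4R,6R)-4-hydroxy-2,2,6-trimethylcyclohexan-1-one | O=C1C(C)(C)C[C@H](O)C[C@H]1C | starting material
2 | (4R,6R)-4-(TBS-oxy)-2,2,6-trimethylcyclohexan-1-one | O=C1C(C)(C)C[C@H](O[Si](C)(C)C(C)(C)C)C[C@H]1C | intermediate
3 | lithium (4R)-4-(TBS-oxy)-2,6,6-trimethylcyclohex-1-en-1-olate | [Li+].[O-]C1=C(C)C[C@@H](O[Si](C)(C)C(C)(C)C)CC1(C)C | intermediate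
4 | (4R)-4-(TBS-oxy)-2,6,6-trimethylcyclohex-1-en-1-yl trifluoromethanesulfonate | CC1=C(OS(=O)(=O)C(F)(F)F)C(C)(C)C[C@H](O[Si](C)(C)C(C)(C)C)C1 | intermediate
5 | carbon monoxide | [C-]#[O+] | starting material
6 | methanol | CO | starting material
7 | methyl (4R)-4-(TBS-oxy)-2,6,6-trimethylcyclohex-1-ene-1-carboxylate | COC(=O)C1=C(C)C[C@@H](O[Si](C)(C)C(C)(C)C)CC1(C)C | intermediate
8 | methyl (4R)-4-hydroxy-2,6,6-trimethylcyclohex-1-ene-1-carboxylate | COC(=O)C1=C(C)C[C@@H](O)CC1(C)C | intermediate
9 | methyl (1R,4S,6S)-4-hydroxy-2,2,6-trimethyl-7-oxabicyclo[4.1.0]heptane-1-carboxylate (cis epoxy ester) | COC(=O)[C@@]1(O2)C(C)(C)C[C@H](O)C[C@@]12C | intermediate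
10 | methyl (1R,2R,4S)-1,2,4-trihydroxy-2,6,6-trimethylcyclohexane-1-carboxylate (ring A triol ester) | COC(=O)[C@@]1(O)C(C)(C)C[C@H](O)C[C@@]1(C)O | intermediate
11 | methyl (1R,2R,4S)-4-(TBS-oxy)-1,2-dihydroxy-2,6,6-trimethylcyclohexane-1-carboxylate | COC(=O)[C@@]1(O)C(C)(C)C[C@H](O[Si](C)(C)C(C)(C)C)C[C@@]1(C)O | intermediate
12 | methyl (1R,2R,4S)-4-(TBS-oxy)-2,6,6-trimethyl-1,2-bis(TMS-oxy)cyclohexane-1-carboxylate | COC(=O)[C@@]1(O[Si](C)(C)C)C(C)(C)C[C@H](O[Si](C)(C)C(C)(C)C)C[C@@]1(C)O[Si](C)(C)C | intermediate
13 | [(1S,2R,4S)-4-(TBS-oxy)-2,6,6-trimethyl-1,2-bis(TMS-oxy)cyclohexyl]methanol | OC[C@@]1(O[Si](C)(C)C)C(C)(C)C[C@H](O[Si](C)(C)C(C)(C)C)C[C@@]1(C)O[Si](C)(C)C | intermediate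
14 | (1R,2R,4S)-4-(TBS-oxy)-2,6,6-trimethyl-1,2-bis(TMS-oxy)cyclohexane-1-carbaldehyde | O=C[C@@]1(O[Si](C)(C)C)C(C)(C)C[C@H](O[Si](C)(C)C(C)(C)C)C[C@@]1(C)O[Si](C)(C)C | intermediate
15 | triethyl 3-methyl-4-phosphonocrotonate, ethyl (2E)-4-(diethoxyphosphoryl)-3-methylbut-2-enoate (E isomer drawn) | CCOC(=O)/C=C(C)/CP(=O)(OCC)OCC | starting material
16 | lithium salt of 15 (lithiated phosphonate) | [Li+].CCOC(=O)/C=C(C)/[CH-]P(=O)(OCC)OCC | intermediate
17 | ethyl (2E,4E)-3-methyl-5-RA-penta-2,4-dienoate | CCOC(=O)/C=C(C)/C=C/[C@@]1(O[Si](C)(C)C)C(C)(C)C[C@H](O[Si](C)(C)C(C)(C)C)C[C@@]1(C)O[Si](C)(C)C | intermediate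
18 | (2E,4E)-3-methyl-5-RA-penta-2,4-dien-1-ol | OC/C=C(C)/C=C/[C@@]1(O[Si](C)(C)C)C(C)(C)C[C@H](O[Si](C)(C)C(C)(C)C)C[C@@]1(C)O[Si](C)(C)C | intermediate
19 | (2E,4E)-3-methyl-5-RA-penta-2,4-dienal | O=C/C=C(C)/C=C/[C@@]1(O[Si](C)(C)C)C(C)(C)C[C@H](O[Si](C)(C)C(C)(C)C)C[C@@]1(C)O[Si](C)(C)C | intermediate
20 | diethyl [(2E)-3-cyano-2-methylprop-2-en-1-yl]phosphonate (E isomer drawn) | N#C/C=C(C)/CP(=O)(OCC)OCC | starting material
21 | lithium salt of 20 (lithiated nitrile phosphonate) | [Li+].N#C/C=C(C)/[CH-]P(=O)(OCC)OCC | intermediate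
22 | (2E,4E,6E,8E)-3,7-dimethyl-9-RA-nona-2,4,6,8-tetraenenitrile | N#C/C=C(C)/C=C/C=C(C)/C=C/[C@@]1(O[Si](C)(C)C)C(C)(C)C[C@H](O[Si](C)(C)C(C)(C)C)C[C@@]1(C)O[Si](C)(C)C | intermediate
23 | N-(diisobutylalumanyl) aldimine of 24 (aluminium aldimine) | CC(C)C[Al](CC(C)C)N=C/C=C(C)/C=C/C=C(C)/C=C/[C@@]1(O[Si](C)(C)C)C(C)(C)C[C@H](O[Si](C)(C)C(C)(C)C)C[C@@]1(C)O[Si](C)(C)C | intermediate
24 | (2E,4E,6E,8E)-3,7-dimethyl-9-RA-nona-2,4,6,8-tetraenal (ring A C20 aldehyde) | O=C/C=C(C)/C=C/C=C(C)/C=C/[C@@]1(O[Si](C)(C)C)C(C)(C)C[C@H](O[Si](C)(C)C(C)(C)C)C[C@@]1(C)O[Si](C)(C)C | intermediate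
25 | [(4R)-4-(TBS-oxy)-2,6,6-trimethylcyclohex-1-en-1-yl]methanol | OCC1=C(C)C[C@@H](O[Si](C)(C)C(C)(C)C)CC1(C)C | intermediate
26 | [(1R,4S,6R)-4-(TBS-oxy)-2,2,6-trimethyl-7-oxabicyclo[4.1.0]heptan-1-yl]methanol (trans epoxy alcohol) | OC[C@]1(O2)C(C)(C)C[C@H](O[Si](C)(C)C(C)(C)C)C[C@]12C | intermediate
27 | (1S,4S,6R)-4-(TBS-oxy)-2,2,6-trimethyl-7-oxabicyclo[4.1.0]heptane-1-carbaldehyde | O=C[C@]1(O2)C(C)(C)C[C@H](O[Si](C)(C)C(C)(C)C)C[C@]12C | intermediate
28 | potassium salt of 15 | [K+].CCOC(=O)/C=C(C)/[CH-]P(=O)(OCC)OCC | intermediate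
29 | ethyl (2E,4E)-5-[(1S,4S,6R)-4-(TBS-oxy)-2,2,6-trimethyl-7-oxabicyclo[4.1.0]heptan-1-yl]-3-methylpenta-2,4-dienoate | CCOC(=O)/C=C(C)/C=C/[C@]1(O2)C(C)(C)C[C@H](O[Si](C)(C)C(C)(C)C)C[C@]12C | intermediate
30 | ethyl (2E)-3-RB-but-2-enoate (C15 furanoid ester, 8′S) | CCOC(=O)\C=C(/C)[C@@H]1C=C2C(C)(C)C[C@H](O[Si](C)(C)C(C)(C)C)C[C@@]2(C)O1 | intermediate
31 | (2E)-3-RB-but-2-en-1-ol | OC\C=C(/C)[C@@H]1C=C2C(C)(C)C[C@H](O[Si](C)(C)C(C)(C)C)C[C@@]2(C)O1 | intermediate
32 | (2E)-3-RB-but-2-enal | O=C\C=C(/C)[C@@H]1C=C2C(C)(C)C[C@H](O[Si](C)(C)C(C)(C)C)C[C@@]2(C)O1 | intermediate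
33 | sodium salt of 15 | [Na+].CCOC(=O)/C=C(C)/[CH-]P(=O)(OCC)OCC | intermediate
34 | ethyl (2E,4E,6E)-3-methyl-7-RB-octa-2,4,6-trienoate | CCOC(=O)\C=C(/C)\C=C\C=C(/C)[C@@H]1C=C2C(C)(C)C[C@H](O[Si](C)(C)C(C)(C)C)C[C@@]2(C)O1 | intermediate
35 | (2E,4E,6E)-3-methyl-7-RB-octa-2,4,6-trien-1-ol | OC\C=C(/C)\C=C\C=C(/C)[C@@H]1C=C2C(C)(C)C[C@H](O[Si](C)(C)C(C)(C)C)C[C@@]2(C)O1 | intermediate
36 | (2E,4E,6E)-1-bromo-3-methyl-7-RB-octa-2,4,6-triene | BrC\C=C(/C)\C=C\C=C(/C)[C@@H]1C=C2C(C)(C)C[C@H](O[Si](C)(C)C(C)(C)C)C[C@@]2(C)O1 | intermediate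
37 | [(2E,4E,6E)-3-methyl-7-RB-octa-2,4,6-trien-1-yl]triphenylphosphonium bromide | [Br-].c1ccccc1[P+](c1ccccc1)(c1ccccc1)C\C=C(/C)\C=C\C=C(/C)[C@@H]1C=C2C(C)(C)C[C@H](O[Si](C)(C)C(C)(C)C)C[C@@]2(C)O1 | intermediate
38 | ylide of 37 | c1ccccc1[P+](c1ccccc1)(c1ccccc1)[CH-]\C=C(/C)\C=C\C=C(/C)[C@@H]1C=C2C(C)(C)C[C@H](O[Si](C)(C)C(C)(C)C)C[C@@]2(C)O1 | intermediate
39 | (3S,5R,6R,3′S,5′R,8′S)-3,3′-bis(TBS-oxy)-5,6-bis(TMS-oxy)-5′,8′-epoxy-5,6,5′,8′-tetrahydro-β,β-carotene (all-E) | CC(/C=C/C=C(C)/C=C/[C@@]1(O[Si](C)(C)C)C(C)(C)C[C@H](O[Si](C)(C)C(C)(C)C)C[C@@]1(C)O[Si](C)(C)C)=C\C=C\C=C(C)\C=C\C=C(/C)[C@@H]1C=C2C(C)(C)C[C@H](O[Si](C)(C)C(C)(C)C)C[C@@]2(C)O1 | intermediate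
40 | CNP0210286.3, (3S,5R,6R,3′S,5′R,8′S)-5′,8′-epoxy-5,6,5′,8′-tetrahydro-β,β-carotene-3,5,6,3′-tetrol (all-E) | CC(/C=C/C=C(C)/C=C/[C@@]1(O)C(C)(C)C[C@H](O)C[C@@]1(C)O)=C\C=C\C=C(C)\C=C\C=C(/C)[C@@H]1C=C2C(C)(C)C[C@H](O)C[C@@]2(C)O1 | target

## Step count and least certain steps

Total: 27 steps. Longest linear sequence: 17 steps (steps 1 to 15, then 26 and 27); the ring B branch runs through steps 1 to 3 and 16 to 25 before the union.

Step 6 (key step). The most likely failure is loss of a proton from the cation-like C5, towards the exocyclic or the C4=C5 alkene, or front-side collapse to the cis diol, outrunning backside attack. The reason is that the trajectory of water to C5 passes a syn-axial C1 methyl group. The fallback replaces intermolecular water by an oxygen tethered to C7, so that ring size fixes the regiochemistry. It sets out from 25 and comes back at 13. 25 is epoxidised with the enantiomeric catalyst (Ti(Oi-Pr)4, L-(+)-diethyl tartrate, t-BuOOH) to the cis epoxy alcohol F1. Boc2O and DMAP convert it into the tert-butyl carbonate F2. BF3·OEt2 at −78 °C lets the carbonate carbonyl oxygen open the oxirane at C5 from the face opposite the oxirane oxygen, with loss of 2-methylpropene, to give the cis-fused six-membered cyclic carbonate F3 (O5 and O7 bridged, O6 free). K2CO3 in methanol cleaves the carbonate to the triol F4. Me3SiOTf and 2,6-lutidine give the tris(trimethylsilyl) ether F5, and brief K2CO3 in methanol at 0 °C removes only the primary silyl group to give 13.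

Step 5. Oxygen transfer may be slow or fail, because the alkene carries an ester and the directing hydroxyl must turn axial beside a C1 methyl group; any non-directed background path would erode the face selectivity. The fallback uses reagent control at the allylic alcohol level and then restores the ester. It sets out from 25 and comes back at 9. The cis epoxy alcohol F1 (made as in the fallback to step 6) is oxidised with Dess–Martin periodinane to the cis epoxy aldehyde F6. NaClO2 with NaH2PO4 and 2-methylbut-2-ene gives the epoxy acid F7. Me3SiCHN2 gives the silylated cis epoxy ester F8, and Bu4NF frees the C3 hydroxyl to give 9.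

Step 11. Addition of the bulky, delocalised phosphonate anion to the neopentyl aldehyde may be slow, leaving time for migration of a silyl group to the adduct alkoxide or for decomposition of 14. The fallback builds the diene by cross-coupling and not by carbonyl olefination. It sets out from 14 and comes back at 17. Takai iodo-olefination (CrCl2, CHI3, THF) gives the (E)-vinyl iodide F9, and a Stille coupling with ethyl (2E)-3-(tributylstannyl)but-2-enoate (Pd(PPh3)4, CuI, DMF) gives 17 with both double bonds defined.

Step 20. Ring closure at C8′ has no facial control, so poor selectivity at C8′ is expected and about half of the material has to go through the recycling loop. In addition, the dienoate makes the allyl cation poorer, so cleavage of the other oxirane bond (C5′–O) may compete. The fallback fixes C8′ by transfer of axial chirality. It sets out from 27 and comes back at 31. Ohira–Bestmann homologation (dimethyl (1-diazo-2-oxopropyl)phosphonate, K2CO3, methanol) gives the epoxy alkyne F10. Sonogashira coupling with ethyl (2E)-3-iodobut-2-enoate (PdCl2(PPh3)2, CuI, Et3N) gives the epoxy enynoate F11. i-Bu2AlH reduces the ester and, bound to the oxirane oxygen, delivers hydride to C8′ in an SN2′ opening to give the (6′R)-allenic diol F12. AgNO3 (cat.) in aqueous acetone should then cyclise the α-hydroxyallene in a 5-endo manner to 31 only, the (R) axis mapping onto (8′S).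

Step 25. The transient bromide 36 may ionise or lose HBr through the polyene (the proton at C8′ sits at the end of the conjugated system) before the phosphine traps it. The fallback reverses the polarity of the union. It sets out from 35 and 24 and comes back at 39. MnO2 oxidises 35 to the ring B C20 aldehyde F13. 24, whose chain ends at the proton-free C6, is reduced with NaBH4 in methanol at 0 °C to the ring A C20 alcohol F14, which is converted in one flask (CBr4, PPh3, 2,6-lutidine; then PPh3) into the ring A C20 phosphonium bromide F15. Wittig condensation of F15 (NaN(SiMe3)2, THF) with F13, followed by the same thermal equilibration, gives 39.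

## Further compounds

F1 | step 6 | [(1S,4S,6S)-4-(TBS-oxy)-2,2,6-trimethyl-7-oxabicyclo[4.1.0]heptan-1-yl]methanol (cis epoxy alcohol) | OC[C@@]1(O2)C(C)(C)C[C@H](O[Si](C)(C)C(C)(C)C)C[C@@]12C
F2 | step 6 | tert-butyl carbonate of F1 | CC(C)(C)OC(=O)OC[C@@]1(O2)C(C)(C)C[C@H](O[Si](C)(C)C(C)(C)C)C[C@@]12C
F3 | step 6 | cis-fused cyclic carbonate bridging O5 and O7 with free 6-OH and 3-O-TBS | O=C1OC[C@@]2(O)C(C)(C)C[C@H](O[Si](C)(C)C(C)(C)C)C[C@@]2(C)O1
F4 | step 6 | (1S,2R,4S)-4-(TBS-oxy)-1-(hydroxymethyl)-2,6,6-trimethylcyclohexane-1,2-diol | OC[C@@]1(O)C(C)(C)C[C@H](O[Si](C)(C)C(C)(C)C)C[C@@]1(C)O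
F5 | step 6 | tris(trimethylsilyl) ether of F4 | C[Si](C)(C)OC[C@@]1(O[Si](C)(C)C)C(C)(C)C[C@H](O[Si](C)(C)C(C)(C)C)C[C@@]1(C)O[Si](C)(C)C
F6 | step 5 | (1R,4S,6S)-4-(TBS-oxy)-2,2,6-trimethyl-7-oxabicyclo[4.1.0]heptane-1-carbaldehyde | O=C[C@@]1(O2)C(C)(C)C[C@H](O[Si](C)(C)C(C)(C)C)C[C@@]12C
F7 | step 5 | (1R,4S,6S)-4-(TBS-oxy)-2,2,6-trimethyl-7-oxabicyclo[4.1.0]heptane-1-carboxylic acid | OC(=O)[C@@]1(O2)C(C)(C)C[C@H](O[Si](C)(C)C(C)(C)C)C[C@@]12C
F8 | step 5 | methyl (1R,4S,6S)-4-(TBS-oxy)-2,2,6-trimethyl-7-oxabicyclo[4.1.0]heptane-1-carboxylate | COC(=O)[C@@]1(O2)C(C)(C)C[C@H](O[Si](C)(C)C(C)(C)C)C[C@@]12C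
F9 | step 11 | RA-substituted (E)-vinyl iodide, (E)-1-iodo-2-RA-ethene | I/C=C/[C@@]1(O[Si](C)(C)C)C(C)(C)C[C@H](O[Si](C)(C)C(C)(C)C)C[C@@]1(C)O[Si](C)(C)C
F10 | step 20 | (4S,6R)-1-ethynyl-4-(TBS-oxy)-2,2,6-trimethyl-7-oxabicyclo[4.1.0]heptane (oxirane trans to the silyloxy group) | C#C[C@]1(O2)C(C)(C)C[C@H](O[Si](C)(C)C(C)(C)C)C[C@]12C
F11 | step 20 | ethyl (2E)-3-methyl-5-[(4S,6R)-4-(TBS-oxy)-2,2,6-trimethyl-7-oxabicyclo[4.1.0]heptan-1-yl]pent-2-en-4-ynoate | CCOC(=O)/C=C(C)/C#C[C@]1(O2)C(C)(C)C[C@H](O[Si](C)(C)C(C)(C)C)C[C@]12C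
F12 | step 20 | (2E)-5-[(2R,4S)-4-(TBS-oxy)-2-hydroxy-2,6,6-trimethylcyclohexylidene]-3-methylpenta-2,4-dien-1-ol with (R) allene axis | OC/C=C(C)/C([H])=[C@@]=C1C(C)(C)C[C@H](O[Si](C)(C)C(C)(C)C)C[C@@]1(C)O
F13 | step 25 | (2E,4E,6E)-3-methyl-7-RB-octa-2,4,6-trienal | O=C\C=C(/C)\C=C\C=C(/C)[C@@H]1C=C2C(C)(C)C[C@H](O[Si](C)(C)C(C)(C)C)C[C@@]2(C)O1
F14 | step 25 | (2E,4E,6E,8E)-3,7-dimethyl-9-RA-nona-2,4,6,8-tetraen-1-ol | OC/C=C(C)/C=C/C=C(C)/C=C/[C@@]1(O[Si](C)(C)C)C(C)(C)C[C@H](O[Si](C)(C)C(C)(C)C)C[C@@]1(C)O[Si](C)(C)C
F15 | step 25 | [(2E,4E,6E,8E)-3,7-dimethyl-9-RA-nona-2,4,6,8-tetraen-1-yl]triphenylphosphonium bromide | [Br-].c1ccccc1[P+](c1ccccc1)(c1ccccc1)C/C=C(C)/C=C/C=C(C)/C=C/[C@@]1(O[Si](C)(C)C)C(C)(C)C[C@H](O[Si](C)(C)C(C)(C)C)C[C@@]1(C)O[Si](C)(C)C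
A1 | alternative 1 | safranol TBS ether | CC1=C(CO[Si](C)(C)C(C)(C)C)C(C)(C)CC=C1
A2 | alternative 1 | bicyclic endoperoxide (needed enantiomer drawn) | CC(C)(C)[Si](C)(C)OC[C@@]1(OO2)C(C)(C)C[C@H]2C=C1C
A3 | alternative 2 | 5′,8′-peroxide (3,6-dihydro-1,2-dioxine) of the ring B C15 ester | CCOC(=O)\C=C(/C)[C@H]1C=C2C(C)(C)C[C@H](O[Si](C)(C)C(C)(C)C)C[C@@]2(C)OO1
A4 | alternative 2 | C15 furanoid ester (same as 30) | CCOC(=O)\C=C(/C)[C@@H]1C=C2C(C)(C)C[C@H](O[Si](C)(C)C(C)(C)C)C[C@@]2(C)O1
A5 | alternative 3 | protected ring A dienyl iodide | I/C=C(C)/C=C/[C@@]1(O[Si](CC)(CC)CC)C(C)(C)C[C@H](O[Si](C)(C)C(C)(C)C)C[C@@]1(C)O[Si](CC)(CC)CC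
A6 | alternative 3 | 4-methylpyrylium tetrafluoroborate | Cc1cc[o+]cc1.F[B-](F)(F)F
A7 | alternative 3 | C20 polyenal of ring A | CC(/C=C/C=C(C)/C=C/[C@@]1(O[Si](CC)(CC)CC)C(C)(C)C[C@H](O[Si](C)(C)C(C)(C)C)C[C@@]1(C)O[Si](CC)(CC)CC)=C\C=O
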